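**Late balance.** Late on, the theta flask stops looking like a race: from 480 min to 600 min the complex with one exchanged slips from 46.6% to 43.1%, and the starting complex falls from 11.0% to 7.5%. Let m, a and b be the fractions of the charge held as starting complex, complex with one exchanged and complex with two exchanged, with b as the remainder. Each suspected exchange trades one incoming ligand for one leaving ligand. At balance, a/m and b/a therefore carry the same ligand ratio, and a·a/(m·b) holds neither ligand. The last reading gives 5.01 for this exchange quotient Q, a comproportionation constant, and the reading before gives 4.66.

all flasks: gas 200 mM (held)

|  | starting complex | temperature | remark | time |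
|---|---|---|---|---|
| theta | 2 M | 35 °C | the very flask that is asked about, followed so far |  |
| eta | 3 M | 30 °C | run made earlier |  |
| flask | 2.0 M | 35 °C |  | 15 h |

| run | time / min | complex with one exchanged / % | starting complex / % |
|---|---|---|---|
| theta | 120 | 26.1 | 65.8 |
| theta | 240 | 44.4 | 38.5 |
| theta | 300 | 46.9 | 28.4 |
| theta | 480 | 46.6 | 11.0 |
| theta | 600 | 43.1 | 7.5 |
| eta | 10.0 | 3.1 | 98.0 |
| eta | 20.0 | 3.0 | 97.0 |
| eta | 30.0 | 7.3 | 94.0 |
| eta | 40.0 | 7.1 | 91.1 |
| eta | 50.0 | 10.3 | 86.4 |

(standard deviation of a reading: 1 percentage point)
* complex with one exchanged, in percent of the starting complex first charged, at 15 h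
* what to do for the largest gain in complex with one exchanged; "none" if nothing gains more than 2 percentage points (south-west / west / north-west / none)
* complex with one exchanged present, with what was taken out counted in, in percent of the starting complex first charged, after west
* complex with one exchanged present, with what was taken out counted in, in percent of the starting complex first charged, after north-west
- south-west: at 15 h raise the temperature by 15 K, then wait 5.0 h
- west: at 15 h take out 90% of the complex with one exchanged then present, then wait 5.0 h
- north-west: change nothing and wait 5.0 h more
- at the start none of incoming ligand is dissolved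
- removed complex with one exchanged is counted in
- what was read earlier has a scatter of 1 percentage point, one standard deviation
- on the list of suspects stand: starting complex + incoming ligand <-> leaving ligand + complex with one exchanged; complex with one exchanged + incoming ligand <-> leaving ligand + complex with two exchanged; gas <-> incoming ligand

**First way.** In logarithms, m loses one decade per 463 min from 120 min to 480 min. That straight line puts m at 1.69% at 15 h.

**Second way.** The count n = a + 2b tells how many exchanges each charged complex has made. Its rate falls from 0.00195 min⁻¹ to 8.75 × 10⁻⁴ min⁻¹, a relaxation time of 187 min. So n reaches 1.51 at 15 h. Solving n, Q and the charge balance together gives b = 56.6%, a = 38.3% and m = 5.17%.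

**The cheat.** The two values of m part. The last interval needs 721 min per decade, longer than the line's slope allows, so the straight line cheats: it reads a reversible fall as one-way decay. My reckoning keeps a = 38.3%.

**The options.** On this reckoning, waiting adds 0.0239 to n, which leaves a slightly lower. West banks 34.4% and drops the quotient in the flask to 0.0501, far below Q. If the old proportions return within 5.0 h, the total reaches 59.5%. The eta run stops at 50.0 min with 86.4% of its starting complex standing, so heating stays unreckoned, and my pick is west.

**Forecast.** The forecast gives 38% (34% to 42%), 51% (44% to 58%) after west and 36% (31% to 41%) after north-west, and picks west: “West wins clearly”.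

**Result.** The flask gives 39.9% at 15 h, and west is best, reaching 59.8% against 39.7% after north-west.

    starting complex + incoming ligand ⇌ leaving ligand + complex with one exchanged (K = 120, k = 0.00250 L mol⁻¹ s⁻¹, Ea = 66.0 kJ mol⁻¹, ΔH = −10.0 kJ mol⁻¹)
    complex with one exchanged + incoming ligand ⇌ leaving ligand + complex with two exchanged (K = 21.0, k = 0.00280 L mol⁻¹ s⁻¹, Ea = 78.0 kJ mol⁻¹, ΔH = −41.0 kJ mol⁻¹)
    gas ⇌ incoming ligand, rate k3*(csat - [incoming ligand]) (kL = 6.80 × 10⁻⁴ s⁻¹)
    (constants at 35 °C)

Left until 9000 min, the flask still shows 39.7%. The same flask charged with 0.50 M ends with starting complex at 0.664% and complex with two exchanged at 81.7%. With Q, these give a = 16.5%, and that neighbour holds 17.6%.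

The numbers in the tables come from a simulation from invented constants, and the scatter is random.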